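Assumption: the target has no stereocentres and no E/Z-isomeric alkenes (both alkenes end in a gem-dimethyl group), so it is achiral and "the single enantiomer given" is the compound itself.

**Retrosynthetic overview**
1. Target 10 ⇒ cut both aryl–prenyl C–C bonds (C3 and C5) in one operation: a double Pd-catalysed decarboxylative C–H prenylation of 2-hydroxy-4,6-dimethoxybenzophenone 5 with methyl prenyl carbonate 7 (proposed new step).
2. 5 ⇒ chelation-controlled mono-O-demethylation of the symmetrical 2,4,6-trimethoxybenzophenone 3 (the two ortho OMe groups are equivalent).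
3. 3 ⇒ Friedel–Crafts benzoylation of 1,3,5-trimethoxybenzene 1 with benzoyl chloride 2; 7 ⇒ prenol 6 + methyl chloroformate.
4. No ring is formed: both benzene rings are bought, and there is no stereocentre to set.

**Route**

Step 1
Reactants: 1 1,3,5-trimethoxybenzene; 2 benzoyl chloride
Product: 3 2,4,6-trimethoxybenzophenone
Conditions: AlCl3 (1.1 equiv), CH2Cl2, 0 °C to rt; then ice/1 M HCl
Reagents that add atoms: none
Why: Friedel–Crafts acylation of a symmetrical, strongly activated arene whose three free positions are equivalent gives one regioisomer, and the twisted, deactivated ketone product does not acylate again.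

Step 2
Reactants: 3 2,4,6-trimethoxybenzophenone
Product: 5 2-hydroxy-4,6-dimethoxybenzophenone, via dichloroboron chelate 4 (not isolated)
Conditions: BCl3 (1.2 equiv, 1 M in CH2Cl2), CH2Cl2, −78 to 0 °C; then H2O
Reagents that add atoms: none
Why: Chelation-controlled Lewis-acid ether cleavage: BCl3 binds the ketone oxygen and removes only a methyl group ortho to the carbonyl (the two are equivalent), and the resulting six-membered O–B–O chelate 4 stops a second cleavage.

Step 3
Reactants: 6 3-methylbut-2-en-1-ol (prenol)
Product: 7 methyl (3-methylbut-2-en-1-yl) carbonate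
Conditions: ClCO2Me (1.2 equiv), pyridine (1.5 equiv), CH2Cl2, 0 °C to rt
Reagents that add atoms: methyl chloroformate, COC(=O)Cl
Why: O-acylation of a primary allylic alcohol with a chloroformate under base takes place at oxygen without allylic transposition.

Step 4
Reactants: 5 2-hydroxy-4,6-dimethoxybenzophenone; 7 methyl (3-methylbut-2-en-1-yl) carbonate (2.4 equiv)
Product: 10 (2-hydroxy-4,6-dimethoxy-3,5-bis(3-methylbut-2-en-1-yl)phenyl)(phenyl)methanone (CNP0230472.0), via O-prenyl ether 8 (not isolated), via 3-prenyl phenol 9 (not isolated)
Conditions: Pd2(dba)3 (2.5 mol %), DPEphos (6 mol %), degassed toluene (0.1 M), 70 °C; neutral work-up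
Reagents that add atoms: none
Why: Proposed new method: double, linear-selective aromatic C–H prenylation of a mono-phenolic o-acylphenol by decarboxylative Pd catalysis – Pd(0) ionises 7 with loss of CO2 to [(DPEphos)Pd(η3-prenyl)]+ MeO−, and methoxide deprotonates the much more acidic chelated phenol to give a contact ion pair in toluene; kinetic O-attack gives ether 8, but its acyl-stabilised phenoxide is a good leaving group, so Pd(0) re-ionises 8 and it serves only as a reservoir, whereas C-attack at C3 and then C5 (each ortho/para to three oxygen donors, i.e. phloroglucinol-like nucleophilicity) followed by re-aromatising tautomerisation is irreversible; the soft carbon nucleophile attacks the unsubstituted CH2 terminus of the η3-prenyl ligand on the wide-bite-angle complex, giving the linear prenyl group, and the acid-free medium avoids chroman formation from the o-prenylphenol; the closest known reaction types are the Tsuji–Trost decarboxylative allylation of phenols, the Pd-catalysed Friedel–Crafts-type C-allylation of naphthols and phloroglucinols, and the Pd-catalysed O-to-C allyl migration of aryl allyl ethers.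

**Compound list**
1 | 1,3,5-trimethoxybenzene | COc1cc(OC)cc(OC)c1 | starting material
2 | benzoyl chloride | O=C(Cl)c1ccccc1 | starting material
3 | 2,4,6-trimethoxybenzophenone | COc1cc(OC)c(C(=O)c2ccccc2)c(OC)c1 | intermediate
4 | 2-(dichloroboryloxy)-4,6-dimethoxybenzophenone (B chelated by the ketone oxygen) | COc1cc(OC)c(C(=O)c2ccccc2)c(OB(Cl)Cl)c1 | intermediate
5 | 2-hydroxy-4,6-dimethoxybenzophenone | COc1cc(OC)c(C(=O)c2ccccc2)c(O)c1 | intermediate
6 | 3-methylbut-2-en-1-ol (prenol) | CC(C)=CCO | starting material
7 | methyl (3-methylbut-2-en-1-yl) carbonate | COC(=O)OCC=C(C)C | intermediate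
8 | 2,4-dimethoxy-6-(3-methylbut-2-en-1-yloxy)benzophenone (O-prenyl ether of 5) | COc1cc(OC)c(C(=O)c2ccccc2)c(OCC=C(C)C)c1 | intermediate
9 | 2-hydroxy-4,6-dimethoxy-3-(3-methylbut-2-en-1-yl)benzophenone | COc1cc(OC)c(C(=O)c2ccccc2)c(O)c1CC=C(C)C | intermediate
10 | (2-hydroxy-4,6-dimethoxy-3,5-bis(3-methylbut-2-en-1-yl)phenyl)(phenyl)methanone, achiral | COc1c(CC=C(C)C)c(O)c(C(=O)c2ccccc2)c(OC)c1CC=C(C)C | target

**Totals**
Total step count: 4. Longest linear sequence: 3 (steps 1, 2, 4); step 3 is a one-step side branch.

**Three steps most likely to fail**

Step 4 (the proposed new step). The risks are that O-prenyl ether 8 accumulates, that the reaction stops at mono-prenyl 9, that a third prenyl group adds with dearomatisation, or that some branched (reverse-prenyl) product forms. The fallback uses known chemistry, sets out from 5 and comes back at 10. Bromination of 5 with NBS (2.05 equiv, MeCN, 0 °C) at the two activated free positions gives 3,5-dibromo-2-hydroxy-4,6-dimethoxybenzophenone F1. A double Stille coupling of F1 with commercial tributyl(3-methylbut-2-en-1-yl)stannane (2.5 equiv, Pd(PPh3)4 10 mol %, DMF, 90 °C) then puts in both linear prenyl groups and gives 10.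

Step 2. The risks are over-demethylation to the 2,6-dihydroxy compound or incomplete conversion. The fallback avoids ether cleavage altogether, sets out from 2 and comes back at 5. Commercial 3,5-dimethoxyphenol (COc1cc(O)cc(OC)c1) is O-benzoylated with 2 (Et3N, CH2Cl2, 0 °C) to give 3,5-dimethoxyphenyl benzoate F2. A Lewis-acid Fries rearrangement of F2 (AlCl3, chlorobenzene, 100 °C) moves the benzoyl group to the position ortho to the phenol oxygen, favoured by chelation, and gives 5.

Step 1. The risk is partial ortho-demethylation or tar formation under AlCl3 (small amounts of 5 formed here are harmless, since 5 is the next product). The fallback replaces the electrophilic acylation by an organolithium addition/oxidation sequence, sets out from 1 and comes back at 3. Lithiation of 1 between two methoxy groups (n-BuLi, TMEDA, THF, 0 °C) gives 2,4,6-trimethoxyphenyllithium F3. This is added to benzaldehyde (−78 °C, then aq NH4Cl) to give racemic (2,4,6-trimethoxyphenyl)(phenyl)methanol F4. Oxidation of F4 with MnO2 (CH2Cl2, rt) gives 3.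

**Further compounds**
F1 | step 4 | 3,5-dibromo-2-hydroxy-4,6-dimethoxybenzophenone | COc1c(Br)c(O)c(C(=O)c2ccccc2)c(OC)c1Br
F2 | step 2 | 3,5-dimethoxyphenyl benzoate | COc1cc(OC)cc(OC(=O)c2ccccc2)c1
F3 | step 1 | 2,4,6-trimethoxyphenyllithium | [Li]c1c(OC)cc(OC)cc1OC
F4 | step 1 | (2,4,6-trimethoxyphenyl)(phenyl)methanol (racemic) | COc1cc(OC)c(C(O)c2ccccc2)c(OC)c1
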